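The amounts in the earlier runs show how the substrate divides, and that division is what I reckon with here.

| flask | substrate | partner | remark | time |
|---|---|---|---|---|
| north-east | 20 mM | 1.8 equiv | run made earlier |  |
| west | 28 mM | 1.8 equiv | run made earlier |  |
| east | 44 mM | 1.8 equiv | run made earlier |  |
| south-west | 20 mM | 0.90 equiv | run made earlier |  |
| Thursday's | 20 mM (fed, over 20 h) | 1.80 equiv | all else is in the flask from the start; the feed brings no volume worth counting | 2.0 d |
| Wednesday's | 20 mM (fed, over 2.0 h) | 1.80 equiv | all else is in the flask from the start; the feed brings no volume worth counting | 2.0 d |
| Sunday's | 20 mM | 1.80 equiv | everything together at the start | 2.0 d |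
| Friday's | 20 mM | 1.80 equiv (fed, over 20 h) | all else is in the flask from the start; the feed brings no volume worth counting | 2.0 d |

- north-east (time / h: target / %, side product / %): 2.50: 0, 54.3; 4.00: 0.4, 59.6; 6.00: 0.9, 61.8; 10.0: 1.8, 63.6; 20.0: 7.6, 63.1; 30.0: 15.4, 63.6
- west (time / d: target / %, side product / %): 0.167: 0, 67.4; 0.500: 3.1, 70.1; 0.833: 6.8, 69.8; 1.25: 11.9, 69.9; 1.67: 17.8, 70.4; 2.50: 25.2, 69.0
- east (time / d: target / %, side product / %): 0.167: 0, 76.5; 0.500: 1.6, 78.0; 0.833: 5.9, 77.5; 1.25: 10.1, 77.8; 1.67: 14.8, 78.4; 2.50: 18.2, 76.9
- south-west (time / d: target / %, side product / %): 0.208: 0.3, 40.5; 0.333: 0, 42.2; 0.625: 3.3, 42.9; 1.25: 14.1, 43.0; 2.50: 33.2, 42.7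

(readings scatter by 0.5 percentage points)

- the flask with the highest share of target in target plus side product ("all alike" if they lie within 1.5 percentage points) (Thursday's / Wednesday's / Sunday's / Friday's / all alike)
- share of target in target plus side product at the end, Thursday's
- share of target in target plus side product at the end, Wednesday's
- share of target in target plus side product at the end, Sunday's
- share of target in target plus side product at the end, Friday's

Substrate leaves by two routes: by itself to intermediate A, and with the partner to side product. At a steady partner level the second route is pseudo-first-order, with a rate proportional to that level. The ratio of the two constants is a concentration, the crossover level: the partner concentration at which both routes run equally fast. At partner level P, the share lost to side product is P/(crossover + P). As partner falls, and if side product is taken as its one use while substrate lasts, the substrate escaping side product equals the crossover times ln(partner charged / partner left). The north-east run, with a reading of 63.6 % side product, reads 16.7 mM. The south-west run, with its smaller partner charge, reads 17.5 mM.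

Sunday's is the north-east recipe. I assume both routes are first order in substrate, so feeding substrate keeps that side product and delays the chain by half the feed. In the west run, the fraction of escaped material that has become target reads 70.1 % at 2.0 d, between two readings, and I take it over to the flasks charged with 20 mM of substrate as an assumption. Interpolated at the delayed times, this gives me 28.6 % for Sunday's, 28.3 % for Wednesday's and 24.3 % for Thursday's.

Friday's needs a count. The early north-east readings, divided between the routes by the crossover, read as a half-life of 2.55 h for substrate on its own route, which is shorter than the 20 h feed. So in Friday's, after one such half-life, the feed has delivered 4.59 mM of partner, below the crossover. Taking that as the level, and subtracting no partner for what side product uses, I expect 21.6 % side product and a share of 71.8 % for Friday's.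

The forecast, holding that “slow substrate feeding does not change the split”, names Friday's, with 22 % for Thursday's, 27 % for Wednesday's, 27.5 % for Sunday's and 75 % for Friday's, the last above my figure.

The flasks give 24.5 % for Thursday's, 28.4 % for Wednesday's, 28.8 % for Sunday's and 76.0 % for Friday's, which holds 17.2 % side product at 2.00 d.

    partner + intermediate C → intermediate D (k = 0.285 /M/min)
    substrate + partner → side product (k = 0.269 /M/min)
    intermediate D → target (k = 6.29 × 10⁻⁴ /min)
    intermediate B → intermediate C (k = 0.00536 /min)
    substrate → intermediate A (k = 0.00464 /min)
    intermediate A → intermediate B (k = 0.00203 /min)

Through the crossover of 16.7 mM, that side product in Friday's corresponds to a steady partner level of 3.47 mM, lower than my 4.59 mM. The neighbour of Thursday's with 12 mM of substrate is charged 21.6 mM of partner, and at that level, held steady, the crossover gives 56.4 % side product; that flask ends with 50.6 %.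

The runs were computed with made-up constants, and the scatter is random.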